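Rings: upper unit A (benzo), B (aryl), C (pyran); lower unit D, E, F. Cuts: the interflavan bond C4(C)–C6(D); in each half the bond C2–aryl; then carbon C3 is taken out of each pyran ring, which leaves one benzofuran, 4, for both halves.
Enabling feature: in ring F (O1, C2, C3, C4, C4a, C8a) O1 flanks C2 and the 7-oxygen of ring D stands para to C4a. O1–C2–C3–C4 at the flav-3-ene level is therefore an aromatic chromenylium ion, which is what a dibromocyclopropane fused to the C2–C3 bond of a 6,7-dioxygenated benzofuran releases on loss of bromide.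
Forward: coumaranone 1 → benzofuran 4 → CBr2 insertion (furan ring becomes pyran ring) → chromene acetal 8, common to both halves → aryl transfer to C2 with either catalyst antipode → flav-3-enes 11 (2R) and 14 (2S).
Lower half: OsO4 adds opposite to the 2-aryl group of 11 (sets C3 and C4, 2,3-trans-3,4-cis), then carbonate 13. Upper half: bromohydrin and epoxide closure on 14 put O3 on the aryl face (2,3-cis), and methanolysis gives 17.
Union: the C4 cation from 17 is attacked by C6 of ring D of 13 opposite to O3 (3,4-trans); carbonate methanolysis and hydrogenolysis finish the synthesis.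
Stereochemistry: C2 of each half comes from the tartaric-acid-derived catalyst (stereoconvergent on racemic 8); the other five centres follow from C2 by substrate control.

Key step: step 3

Assumption: 6,7-dihydroxybenzofuran-3(2H)-one (1) and 4-(benzyloxy)phenylboronic acid (9) are catalogue compounds, and the L-tartaric-acid-derived catalyst is taken to give the 2R flavene; should the sense be the opposite, the catalysts of steps 6 and 9 change places.

Step 1
Reactants: 1 6,7-dihydroxybenzofuran-3(2H)-one
Product: 2 6,7-bis(benzyloxy)benzofuran-3(2H)-one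
Conditions: BnBr (2.2 equiv), K2CO3, DMF, rt
Reagents that add atoms: benzyl bromide, BrCc1ccccc1
Why: Williamson ether synthesis; with a weak base at room temperature the two acidic phenols should be alkylated well before the C2 methylene, so O-benzylation should prevail over C-benzylation.

Step 2
Reactants: 2 6,7-bis(benzyloxy)benzofuran-3(2H)-one
Product: 4 6,7-bis(benzyloxy)benzofuran, via dihydrobenzofuran-3-ol 3 (not isolated)
Conditions: NaBH4, MeOH–THF, 0 °C; then 2 M HCl, rt
Reagents that add atoms: none
Why: Borohydride carbonyl reduction followed by acid-catalysed E1 dehydration; the 3-ol is a p-alkoxybenzylic alcohol that ionises easily and loses a C2 proton to give the aromatic furan ring.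

Step 3
Reactants: 4 6,7-bis(benzyloxy)benzofuran
Product: 7 7,8-bis(benzyloxy)-3-bromo-2-ethoxy-2H-chromene (racemic), via dibromocyclopropane adduct 5 (not isolated), via 3-bromochromenylium bromide 6 (not isolated)
Conditions: CHBr3 (2 equiv), KOtBu (2.2 equiv), toluene, −20 °C; then EtOH (excess), K2CO3, 40 °C
Reagents that add atoms: bromoform, BrC(Br)Br; ethanol, CCO
Why: Dibromocarbene, formed from bromoform by alpha-elimination, should add in a concerted cheletropic [2+1] syn fashion to the enol-ether-like C2=C3 bond of 4, closing the three-membered ring of 5 cis on the furan ring and dearomatising it. The endo bromide of 5 then leaves with concerted disrotatory two-electron electrocyclic opening of the shared C–C bond (Woodward–Hoffmann–DePuy rule), pushed by the lone pair of O1 and by the benzyloxy group para to the benzylic terminus, so the five-membered ring (O1, the two sp3 carbons, C3a, C7a) takes up the carbene carbon and becomes the aromatic six-membered chromenylium ion 6, the new atom being C3 of ring F and of ring C. Ethanol adds at C2, next to O1, to give acetal 7; the closest known reaction type is the dihalocarbene ring enlargement of benzofurans, indoles and cyclic enol ethers (Ciamician–Dennstedt type). No ring is closed in the enlargement itself, since the six-membered ring arises by cleavage of the zero bridge and only the cyclopropane is closed. The acetal carbon forms as a racemate, which is harmless because steps 6 and 9 ionise it again. The step needs carbene addition at the furan double bond rather than at the arenes or the benzylic C–H bonds, which the enol-ether nucleophilicity secures; it needs capture at C2 rather than C4, which is the thermodynamic acetal position; and it needs exclusion of water and hydroxide, which the anhydrous alkoxide base provides, so that no 3-bromolactol can contract back to a benzofuran.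

Step 4
Reactants: 7 7,8-bis(benzyloxy)-3-bromo-2-ethoxy-2H-chromene
Product: 8 7,8-bis(benzyloxy)-2-ethoxy-2H-chromene (racemic)
Conditions: Bu3SnH (1.2 equiv), AIBN (cat.), toluene, 80 °C
Reagents that add atoms: none
Why: Radical-chain hydrodehalogenation of the vinyl bromide with tin hydride; the neutral conditions should leave the acetal and the benzyl ethers untouched, and no stereocentre of consequence is present yet.

Step 5
Reactants: 9 4-(benzyloxy)phenylboronic acid
Product: 10 diethyl [4-(benzyloxy)phenyl]boronate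
Conditions: EtOH, toluene, azeotropic removal of water
Reagents that add atoms: ethanol, CCO
Why: Boronic acid esterification driven by removal of water; it gives the exchangeable boronate needed for ligand exchange with the chiral diol acid.

Step 6
Reactants: 8 7,8-bis(benzyloxy)-2-ethoxy-2H-chromene; 10 diethyl [4-(benzyloxy)phenyl]boronate
Product: 11 (2R)-7,8-bis(benzyloxy)-2-[4-(benzyloxy)phenyl]-2H-chromene
Conditions: 10 (1.5 equiv), (2R,3R)-4-(dibenzylamino)-2,3-dihydroxy-4-oxobutanoic acid (10 mol %), Yb(OTf)3 (5 mol %), EtOAc, −20 °C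
Reagents that add atoms: none
Why: Enantioselective boronate addition to a chromene acetal (Petasis-type arylation of an oxocarbenium ion): the racemic acetal is ionised to the achiral chromenylium ion and the tartrate-bound aryl boronate delivers the aryl group irreversibly to one face of C2, so both acetal antipodes should converge on 11.

Step 7
Reactants: 11 (2R)-7,8-bis(benzyloxy)-2-[4-(benzyloxy)phenyl]-2H-chromene
Product: 12 (2S,3R,4R)-7,8-bis(benzyloxy)-2-[4-(benzyloxy)phenyl]chromane-3,4-diol
Conditions: OsO4 (2 mol %), NMO, acetone–H2O, 0 °C to rt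
Reagents that add atoms: N-methylmorpholine N-oxide, C[N+]1([O-])CCOCC1; water, O
Why: Upjohn dihydroxylation; the concerted syn addition of OsO4 to the face of C3=C4 opposite the 2-aryl group sets C3 and C4 together and should give the 2,3-trans-3,4-cis diol.

Step 8
Reactants: 12 (2S,3R,4R)-7,8-bis(benzyloxy)-2-[4-(benzyloxy)phenyl]chromane-3,4-diol
Product: 13 cyclic 3,4-carbonate of 12 (cis-fused 1,3-dioxolan-2-one, configuration of 12 retained)
Conditions: 1,1'-carbonyldiimidazole (1.3 equiv), CH2Cl2, rt
Reagents that add atoms: 1,1'-carbonyldiimidazole, O=C(n1ccnc1)n1ccnc1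
Why: Carbonylation of a cis-1,2-diol to the five-membered cyclic carbonate; it masks both hydroxyls and makes the benzylic C4–O bond a poor leaving group for step 12.

Step 9
Reactants: 8 7,8-bis(benzyloxy)-2-ethoxy-2H-chromene; 10 diethyl [4-(benzyloxy)phenyl]boronate
Product: 14 (2S)-7,8-bis(benzyloxy)-2-[4-(benzyloxy)phenyl]-2H-chromene
Conditions: 10 (1.5 equiv), (2S,3S)-4-(dibenzylamino)-2,3-dihydroxy-4-oxobutanoic acid (10 mol %), Yb(OTf)3 (5 mol %), EtOAc, −20 °C
Reagents that add atoms: none
Why: The same enantioselective boronate addition to the chromene acetal as in step 6, run with the mirror-image catalyst, so C2 should form with the opposite configuration.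

Step 10
Reactants: 14 (2S)-7,8-bis(benzyloxy)-2-[4-(benzyloxy)phenyl]-2H-chromene
Product: 15 (2R,3S,4R)-7,8-bis(benzyloxy)-2-[4-(benzyloxy)phenyl]-3-bromochroman-4-ol
Conditions: NBS (1.05 equiv), THF–H2O, 0 °C
Reagents that add atoms: N-bromosuccinimide, O=C1CCC(=O)N1Br; water, O
Why: Bromohydrin formation by electrophilic anti addition; bromine engages the p-alkoxystyrene-type double bond (more reactive than the arenes) on the face opposite the 2-aryl group and water opens at the benzylic C4 from the other face.

Step 11
Reactants: 15 (2R,3S,4R)-7,8-bis(benzyloxy)-2-[4-(benzyloxy)phenyl]-3-bromochroman-4-ol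
Product: 17 (2R,3R,4S)-7,8-bis(benzyloxy)-2-[4-(benzyloxy)phenyl]-4-methoxychroman-3-ol, via cis-epoxide 16 (not isolated)
Conditions: K2CO3 (2 equiv), MeOH, rt
Reagents that add atoms: methanol, CO
Why: Intramolecular Williamson closure with inversion at C3 places the oxygen on the face of the 2-aryl group (2,3-cis), and the labile p-alkoxybenzylic epoxide is opened by methanol at C4 from the opposite face; the C4 configuration is of no consequence because C4 is ionised in step 12.

Step 12
Reactants: 17 (2R,3R,4S)-7,8-bis(benzyloxy)-2-[4-(benzyloxy)phenyl]-4-methoxychroman-3-ol; 13 cyclic 3,4-carbonate of 12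
Product: 18 lower-unit 3,4-carbonate of 19 (interflavan bond C4 of ring C to C6 of ring D)
Conditions: 13 (3 equiv, excess recovered), TMSOTf (0.3 equiv), 4 Å molecular sieves, CH2Cl2, −78 to −40 °C, slow addition of 17; Et3N quench
Reagents that add atoms: none
Why: Lewis-acid-mediated Friedel–Crafts alkylation through the flavan-4-yl (o,p-dialkoxybenzyl) cation; C6 of ring D (ortho to the 7-oxygen, para to O1) should attack the face opposite the 3-hydroxyl and 2-aryl groups to set C4 as 3,4-trans, while the excess of 13 and the slow addition hold back self-condensation.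

Step 13
Reactants: 18 lower-unit 3,4-carbonate of 19
Product: 19 hexa-O-benzyl ether of 20 (benzyl on O7, O8 and O4' of both units)
Conditions: K2CO3 (0.2 equiv), MeOH–THF, 0 °C to rt
Reagents that add atoms: none
Why: Base-catalysed transesterification of the cyclic carbonate; no C–O bond at a stereocentre is broken, and the phenols are still protected while base is present.

Step 14
Reactants: 19 hexa-O-benzyl ether of 20
Product: 20 (2R,3R,4S)-2-(4-hydroxyphenyl)-4-[(2S,3R,4R)-3,4,7,8-tetrahydroxy-2-(4-hydroxyphenyl)chroman-6-yl]chromane-3,7,8-triol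
Conditions: H2 (1 atm), Pd(OH)2/C, THF–MeOH (degassed), rt
Reagents that add atoms: none
Why: Catalytic hydrogenolysis of six aryl benzyl ethers; in neutral medium the secondary benzylic C4–OH of ring F, the two cyclic C2–O1 bonds and the interflavan bond are cleaved far more slowly than O-benzyl groups, so no stereocentre should be touched.

Compound list
1 | 6,7-dihydroxybenzofuran-3(2H)-one | O=C1COc2c1ccc(O)c2O | starting material
2 | 6,7-bis(benzyloxy)benzofuran-3(2H)-one | O=C1COc2c1ccc(OCc1ccccc1)c2OCc1ccccc1 | intermediate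
3 | 6,7-bis(benzyloxy)-2,3-dihydrobenzofuran-3-ol (racemic, not isolated) | OC1COc2c1ccc(OCc1ccccc1)c2OCc1ccccc1 | intermediate
4 | 6,7-bis(benzyloxy)benzofuran | c1coc2c1ccc(OCc1ccccc1)c2OCc1ccccc1 | intermediate
5 | 3,4-bis(benzyloxy)-1,1-dibromo-1a,6b-dihydro-1H-cyclopropa[b]benzofuran (cis-fused, racemic, one antipode drawn, not isolated) | BrC1(Br)[C@H]2Oc3c(OCc4ccccc4)c(OCc4ccccc4)ccc3[C@@H]12 | intermediate
6 | 7,8-bis(benzyloxy)-3-bromochromenylium bromide (not isolated) | c1c(Br)c[o+]c2c(OCc3ccccc3)c(OCc3ccccc3)ccc12.[Br-] | intermediate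
7 | 7,8-bis(benzyloxy)-3-bromo-2-ethoxy-2H-chromene (racemic) | CCOC1Oc2c(OCc3ccccc3)c(OCc3ccccc3)ccc2C=C1Br | intermediate
8 | 7,8-bis(benzyloxy)-2-ethoxy-2H-chromene (racemic) | CCOC1Oc2c(OCc3ccccc3)c(OCc3ccccc3)ccc2C=C1 | intermediate
9 | 4-(benzyloxy)phenylboronic acid | OB(O)c1ccc(OCc2ccccc2)cc1 | starting material
10 | diethyl [4-(benzyloxy)phenyl]boronate | CCOB(OCC)c1ccc(OCc2ccccc2)cc1 | intermediate
11 | (2R)-7,8-bis(benzyloxy)-2-[4-(benzyloxy)phenyl]-2H-chromene | c1cc2c(c(OCc3ccccc3)c1OCc1ccccc1)O[C@@H](c1ccc(OCc3ccccc3)cc1)C=C2 | intermediate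
12 | (2S,3R,4R)-7,8-bis(benzyloxy)-2-[4-(benzyloxy)phenyl]chromane-3,4-diol | c1cc2c(c(OCc3ccccc3)c1OCc1ccccc1)O[C@@H](c1ccc(OCc3ccccc3)cc1)[C@H](O)[C@@H]2O | intermediate
13 | cyclic 3,4-carbonate of 12 (cis-fused) | c1cc2c(c(OCc3ccccc3)c1OCc1ccccc1)O[C@@H](c1ccc(OCc3ccccc3)cc1)[C@H](O3)[C@@H]2OC3=O | intermediate
14 | (2S)-7,8-bis(benzyloxy)-2-[4-(benzyloxy)phenyl]-2H-chromene | c1cc2c(c(OCc3ccccc3)c1OCc1ccccc1)O[C@H](c1ccc(OCc3ccccc3)cc1)C=C2 | intermediate
15 | (2R,3S,4R)-7,8-bis(benzyloxy)-2-[4-(benzyloxy)phenyl]-3-bromochroman-4-ol | c1cc2c(c(OCc3ccccc3)c1OCc1ccccc1)O[C@H](c1ccc(OCc3ccccc3)cc1)[C@@H](Br)[C@@H]2O | intermediate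
16 | (2R)-7,8-bis(benzyloxy)-2-[4-(benzyloxy)phenyl]-3,4-epoxychromane, oxirane on the face of the 2-aryl group (not isolated) | c1cc2c(c(OCc3ccccc3)c1OCc1ccccc1)O[C@H](c1ccc(OCc3ccccc3)cc1)[C@H](O3)[C@@H]23 | intermediate
17 | (2R,3R,4S)-7,8-bis(benzyloxy)-2-[4-(benzyloxy)phenyl]-4-methoxychroman-3-ol | c1cc2c(c(OCc3ccccc3)c1OCc1ccccc1)O[C@H](c1ccc(OCc3ccccc3)cc1)[C@H](O)[C@H]2OC | intermediate
18 | lower-unit 3,4-carbonate of 19 | c1cc2c(c(OCc3ccccc3)c1OCc1ccccc1)O[C@H](c1ccc(OCc3ccccc3)cc1)[C@H](O)[C@H]2c1cc2c(c(OCc3ccccc3)c1OCc1ccccc1)O[C@@H](c1ccc(OCc3ccccc3)cc1)[C@H](O3)[C@@H]2OC3=O | intermediate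
19 | hexa-O-benzyl ether of 20 | c1cc2c(c(OCc3ccccc3)c1OCc1ccccc1)O[C@H](c1ccc(OCc3ccccc3)cc1)[C@H](O)[C@H]2c1cc2c(c(OCc3ccccc3)c1OCc1ccccc1)O[C@@H](c1ccc(OCc3ccccc3)cc1)[C@H](O)[C@@H]2O | intermediate
20 | (2R,3R,4S)-2-(4-hydroxyphenyl)-4-[(2S,3R,4R)-3,4,7,8-tetrahydroxy-2-(4-hydroxyphenyl)chroman-6-yl]chromane-3,7,8-triol (CNP0391561.9) | Oc1ccc([C@H]2Oc3c(ccc(O)c3O)[C@H](c3cc4c(c(O)c3O)O[C@@H](c3ccc(O)cc3)[C@H](O)[C@@H]4O)[C@H]2O)cc1 | target

Total step count: 14. Longest linear sequence: 10 steps (1, 2, 3, 4, 6, 7, 8, 12, 13, 14; the upper branch 1, 2, 3, 4, 9, 10, 11, 12, 13, 14 is equally long).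

Steps most likely to fail

Step 3. The very electron-rich adduct may open before the ethanol stage and be captured by tert-butoxide. Adventitious hydroxide may trigger ring contraction back to a benzofuran, and the carbene may insert into benzylic C–H bonds of the protecting groups.
- The fallback sets out from 4 and returns at 8.
- Ozonolysis of the furan double bond (O3, CH2Cl2–MeOH, −78 °C; Me2S), then methanolysis of the aryl formate (K2CO3, MeOH), would give 3,4-bis(benzyloxy)-2-hydroxybenzaldehyde F1.
- Wittig olefination with ethyl (triphenylphosphoranylidene)acetate would give ethyl (E)-3-[3,4-bis(benzyloxy)-2-hydroxyphenyl]acrylate F2.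
- In hot N,N-diethylaniline F2 isomerises and lactonises to 7,8-bis(benzyloxy)coumarin F3.
- DIBAL-H (toluene, −78 °C) would give 7,8-bis(benzyloxy)-2H-chromen-2-ol F4, and EtOH with pyridinium p-toluenesulfonate would give 8.

Step 6 (and its mirror image, step 9). The 7-oxygenated chromenylium ion is so well stabilised that uncatalysed aryl transfer from free boronate may compete with the catalyst-bound pathway and erode facial selectivity at C2.
- The fallback sets out from 8 and 10 and returns at 11 and at 14.
- The addition is run with Yb(OTf)3 alone to give the racemate, which consists of 11 and 14.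
- The two antipodes are separated by preparative supercritical-fluid chromatography on an amylose tris(3,5-dimethylphenylcarbamate) phase.
- Both antipodes are needed, so the resolution discards nothing and replaces steps 6 and 9 together.

Step 12. The cation may be intercepted by ring A of a second molecule of the electrophile (oligomerisation). Attack at C5 or on ring E may lower regioselectivity, and the benzylic carbonate of the nucleophile may ionise.
- The fallback sets out from 17 and returns at 20, using a blocking group instead of an excess of nucleophile.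
- NBS (1 equiv, CH2Cl2, −20 °C) should brominate C6 of ring A to give (2R,3R,4S)-7,8-bis(benzyloxy)-2-[4-(benzyloxy)phenyl]-6-bromo-4-methoxychroman-3-ol F5.
- F5 can no longer act as a nucleophile and is coupled with 13 (1.2 equiv, TMSOTf) to give the ring-A 6-bromo derivative of 18 F6.
- K2CO3 in MeOH gives the ring-A 6-bromo derivative of 19 F7.
- H2, Pd(OH)2/C, NaOAc removes the bromine together with the six benzyl groups to give 20.

Further compounds
F1 | step 3 | 3,4-bis(benzyloxy)-2-hydroxybenzaldehyde | O=Cc1ccc(OCc2ccccc2)c(OCc2ccccc2)c1O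
F2 | step 3 | ethyl (E)-3-[3,4-bis(benzyloxy)-2-hydroxyphenyl]acrylate | CCOC(=O)/C=C/c1ccc(OCc2ccccc2)c(OCc2ccccc2)c1O
F3 | step 3 | 7,8-bis(benzyloxy)coumarin | O=C1C=Cc2ccc(OCc3ccccc3)c(OCc3ccccc3)c2O1
F4 | step 3 | 7,8-bis(benzyloxy)-2H-chromen-2-ol (racemic) | OC1C=Cc2ccc(OCc3ccccc3)c(OCc3ccccc3)c2O1
F0 | step 6 | none | none
F5 | step 12 | (2R,3R,4S)-7,8-bis(benzyloxy)-2-[4-(benzyloxy)phenyl]-6-bromo-4-methoxychroman-3-ol | Brc1cc2c(c(OCc3ccccc3)c1OCc1ccccc1)O[C@H](c1ccc(OCc3ccccc3)cc1)[C@H](O)[C@H]2OC
F6 | step 12 | ring-A 6-bromo derivative of 18 | Brc1cc2c(c(OCc3ccccc3)c1OCc1ccccc1)O[C@H](c1ccc(OCc3ccccc3)cc1)[C@H](O)[C@H]2c1cc2c(c(OCc3ccccc3)c1OCc1ccccc1)O[C@@H](c1ccc(OCc3ccccc3)cc1)[C@H](O3)[C@@H]2OC3=O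
F7 | step 12 | ring-A 6-bromo derivative of 19 | Brc1cc2c(c(OCc3ccccc3)c1OCc1ccccc1)O[C@H](c1ccc(OCc3ccccc3)cc1)[C@H](O)[C@H]2c1cc2c(c(OCc3ccccc3)c1OCc1ccccc1)O[C@@H](c1ccc(OCc3ccccc3)cc1)[C@H](O)[C@@H]2O
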